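## Retrosynthetic overview

1. Ring labels: A is the methoxy ring (OMe, OAr and CH2 on adjacent carbons). B is the meta-linked ring on the oxygen of A. C is the phenol ring. D is the para-linked ring. The feature used: the ether carbon of A (C2) lies ortho, and the ether carbon of D (C4) lies para, to the two carbons of the same A–CH2CH2–D bridge.
2. The target comes by global hydrogenolysis from the 18-membered macrocycle that carries this bridge as a 1,2-dione (benzil) and the ring C phenol as its benzyl ether.
3. The macrocyclic dione comes from a one-flask double SNAr. It forms both diaryl ether bonds, first C3(ring C)–O–C4(ring D) and then C3(ring B)–O–C2(ring A), and the only ring, from two bibenzyl-level halves.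
4. The halves are 2,4'-difluoro-3-methoxybenzil (Sonogashira coupling, alkyne oxidation) and a B–CH2CH2–C bibenzyl (hydroboration/B-alkyl Suzuki coupling). Its ring C OH is free and its ring B oxygen is an O-TIPS ether, which fixes the order of the two substitutions.
5. Ring order: only the macrocycle is formed, and it is closed by the second SNAr. No stereocentre arises.

Key step: step 6

Assumption: the SMILES holds no stereocentre and no stereogenic double bond, and the 18-membered cyclophane is taken as conformationally mobile at room temperature. The compound is therefore treated as achiral and no enantiocontrol is needed.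

## Route

Step 1
Reactants: 1 1-bromo-2-fluoro-3-methoxybenzene; 2 1-ethynyl-4-fluorobenzene
Product: 3 2-fluoro-1-[(4-fluorophenyl)ethynyl]-3-methoxybenzene
Conditions: PdCl2(PPh3)2 (3 mol%), CuI (5 mol%), Et3N, 80 °C
Reagents that add atoms: none
Why: Sonogashira coupling, in which Pd(0) inserts only into the C–Br bond and both C–F bonds stay untouched.

Step 2
Reactants: 3 2-fluoro-1-[(4-fluorophenyl)ethynyl]-3-methoxybenzene
Product: 4 1-(2-fluoro-3-methoxyphenyl)-2-(4-fluorophenyl)ethane-1,2-dione
Conditions: PdI2 (2 mol%), DMSO, 140 °C
Reagents that add atoms: dimethyl sulfoxide, CS(C)=O (oxygen donor, two equivalents)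
Why: Palladium-catalysed DMSO oxidation of a diarylalkyne to the benzil, a substrate class without alpha-hydrogens that cannot be over-oxidised and that tolerates aryl fluoride and anisole groups.

Step 3
Reactants: 5 3-bromophenol
Product: 6 (3-bromophenoxy)tri(propan-2-yl)silane
Conditions: TIPSCl (1.1 equiv), imidazole (2 equiv), DMF, rt
Reagents that add atoms: chlorotri(propan-2-yl)silane, CC(C)[Si](Cl)(C(C)C)C(C)C
Why: Standard imidazole-mediated O-silylation; TIPS is chosen because aryl TIPS ethers should withstand aqueous phosphate and solid carbonate but are cleaved by soluble fluoride.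

Step 4
Reactants: 7 4-(benzyloxy)-3-hydroxybenzaldehyde
Product: 8 2-(benzyloxy)-5-ethenylphenol
Conditions: Ph3PCH3Br (2.5 equiv), KOtBu (3.5 equiv), THF, 0 °C to rt; aq. NH4Cl
Reagents that add atoms: methyltriphenylphosphonium bromide, C[P+](c1ccccc1)(c1ccccc1)c1ccccc1.[Br-]
Why: Wittig methylenation run on the phenoxide, whose oxygen is meta to the formyl group and so does not deactivate it.

Step 5
Reactants: 8 2-(benzyloxy)-5-ethenylphenol; 6 (3-bromophenoxy)tri(propan-2-yl)silane
Product: 10 2-(benzyloxy)-5-[2-(3-{[tri(propan-2-yl)silyl]oxy}phenyl)ethyl]phenol, via bis(9-BBN) adduct 9 (not isolated)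
Conditions: 9-BBN (2.2 equiv), THF, 0 °C to rt; then 6, PdCl2(dppf) (5 mol%), K3PO4 (3 M aq.), DMF, 60 °C
Reagents that add atoms: 9-borabicyclo[3.3.1]nonane, B1C2CCCC1CCC2 (its boron units stand only in 9; only hydrogen stays in 10)
Why: Anti-Markovnikov hydroboration followed by B-alkyl Suzuki–Miyaura coupling gives the saturated B–CH2CH2–C bridge directly, so the benzyl ether never meets hydrogenation, and the first equivalent of borane masks the phenol as a borinate that the aqueous base releases again.

Step 6
Reactants: 10 2-(benzyloxy)-5-[2-(3-{[tri(propan-2-yl)silyl]oxy}phenyl)ethyl]phenol; 4 1-(2-fluoro-3-methoxyphenyl)-2-(4-fluorophenyl)ethane-1,2-dione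
Product: 13 macrocyclic benzil (target skeleton whose A–D bridge is C(=O)–C(=O) and whose ring C oxygen is benzylated), via open mono-ether 11 (not isolated), via caesium phenoxide 12 (not isolated)
Conditions: (i) K2CO3 (1.1 equiv), DMF, 4 Å MS, 60 °C, 0.1 M; (ii) slow transfer (12 h) into CsF (5 equiv), DMF, 110 °C, final 2 mM
Reagents that add atoms: caesium fluoride, [Cs+].[F-] (supplies only the counter-ion of 12; nothing of it stays in 13)
Why: Both substitutions are addition–elimination SNAr reactions through Meisenheimer complexes whose charge is taken up by the 1,2-dione: the carbonyl next to ring D lies para to C4–F and the carbonyl next to ring A lies ortho to C2–F, so one functional group activates both ether carbons. The closest known reaction type is the carbonate- or fluoride-mediated condensation of bisphenols or their silyl ethers with 4,4'-difluorobenzil and related bis(fluoroaryl) ketones, which gives poly(aryl ether)s at high concentration and macrocyclic aryl ether ketones at low concentration. Stage (i) joins the halves: only the ring C phenoxide is available, and it should take the unhindered para C–F of ring D rather than the C–F of ring A, which is flanked by OMe and the aroyl group. Stage (ii) closes the 18-membered ring: fluoride cleaves the aryl O–Si bond and the unhindered ring B phenoxide displaces the ring A fluoride in an end-to-end macrocyclisation under pseudo-high dilution, which regenerates fluoride. The selectivity needed is the pairing C to D and B to A, because rings B and C are both 3-oxygenated and the bibenzyl is pseudo-symmetric; the free OH/O-TIPS difference secures it and sterics back it, since the wrong pairing would have to bring the ortho-benzyloxy phenoxide to the doubly flanked carbon of ring A. No stereocentre is formed, and the skewed benzil unit should act as a turn that brings the chain ends together.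

Step 7
Reactants: 13 macrocyclic benzil
Product: 14 target, CNP0309263.0
Conditions: H2 (5 bar), Pd(OH)2/C, AcOH–EtOAc 1:1, 50 °C
Reagents that add atoms: none
Why: Palladium-catalysed hydrogenation and benzylic C–O hydrogenolysis should take both aryl ketones through the carbinols to CH2, helped by the ortho- and para-aryloxy donors, and cleave the O-benzyl ether in the same operation, while OMe and the diaryl ethers are inert.

## Compound list

1 | 1-bromo-2-fluoro-3-methoxybenzene | COc1cccc(Br)c1F | starting material
2 | 1-ethynyl-4-fluorobenzene | C#Cc1ccc(F)cc1 | starting material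
3 | 2-fluoro-1-[(4-fluorophenyl)ethynyl]-3-methoxybenzene | COc1cccc(C#Cc2ccc(F)cc2)c1F | intermediate
4 | 1-(2-fluoro-3-methoxyphenyl)-2-(4-fluorophenyl)ethane-1,2-dione | COc1cccc(C(=O)C(=O)c2ccc(F)cc2)c1F | intermediate
5 | 3-bromophenol | Oc1cccc(Br)c1 | starting material
6 | (3-bromophenoxy)tri(propan-2-yl)silane | CC(C)[Si](Oc1cccc(Br)c1)(C(C)C)C(C)C | intermediate
7 | 4-(benzyloxy)-3-hydroxybenzaldehyde | O=Cc1ccc(OCc2ccccc2)c(O)c1 | starting material
8 | 2-(benzyloxy)-5-ethenylphenol | C=Cc1ccc(OCc2ccccc2)c(O)c1 | intermediate
9 | bis(9-BBN) adduct of 8 (B-alkyl borane, phenol as O-borinate; not isolated) | B1(CCc2ccc(OCc3ccccc3)c(OB3C4CCCC3CCC4)c2)C2CCCC1CCC2 | intermediate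
10 | 2-(benzyloxy)-5-[2-(3-{[tri(propan-2-yl)silyl]oxy}phenyl)ethyl]phenol | CC(C)[Si](Oc1cccc(CCc2ccc(OCc3ccccc3)c(O)c2)c1)(C(C)C)C(C)C | intermediate
11 | open mono-ether (ring C–O–ring D formed, ring A C–F and ring B O-TIPS intact; not isolated) | COc1cccc(C(=O)C(=O)c2ccc(Oc3cc(CCc4cccc(O[Si](C(C)C)(C(C)C)C(C)C)c4)ccc3OCc3ccccc3)cc2)c1F | intermediate
12 | caesium phenoxide of desilylated 11 (not isolated) | [Cs+].COc1cccc(C(=O)C(=O)c2ccc(Oc3cc(CCc4cccc([O-])c4)ccc3OCc3ccccc3)cc2)c1F | intermediate
13 | macrocyclic benzil, O-benzyl protected | COc1cccc2c1Oc1cccc(c1)CCc1ccc(OCc3ccccc3)c(c1)Oc1ccc(cc1)C(=O)C2=O | intermediate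
14 | CNP0309263.0 | COc1cccc2c1Oc1cccc(c1)CCc1ccc(O)c(c1)Oc1ccc(cc1)CC2 | target

## Step count and risks

Total step count: 7
Longest linear sequence: 4 steps (for example steps 4, 5, 6, 7)

**Step 6.**
- Risks:
  - Oligomerisation may outrun ring closure at the hindered ring A carbon.
  - The silyl group may be lost early in stage (i), which would blur the pairing of the two phenoxides.
  - Adventitious hydroxide may degrade the dione by a benzilic acid type rearrangement.
- Fallback: the macrocyclisation is moved from C–O to C=C bond formation and no dione is used.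
  - It sets out from 10, which is arylated with 4-fluorobenzaldehyde (K2CO3, DMF, 90 °C) to the mono-aldehyde F1.
  - CsF and 2-fluoro-3-methoxybenzaldehyde (DMF, 100 °C) then give the dialdehyde F2 by desilylative SNAr.
  - An intramolecular McMurry coupling (TiCl4, Zn, pyridine, THF, reflux, slow addition) closes the ring to the macrocyclic stilbene F3, an E/Z mixture.
  - H2 over Pd/C saturates the alkene and removes the benzyl group, so the fallback comes back to the route at 14.

**Step 7.**
- Risks:
  - The reduction may stall at the 1,2-diol stage.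
  - If acid is raised to force it, ionisation of the ring A carbinol may lead to Friedel–Crafts attack on ring B.
- Fallback: the oxygens are removed as activated esters under neutral conditions.
  - It sets out from 13, which is reduced with NaBH4 (THF–MeOH, 0 °C) to the diol F4, a diastereomer mixture whose two centres are erased later.
  - The diol is acetylated (Ac2O, pyridine, DMAP) to the diacetate F5.
  - Neutral hydrogenolysis (H2, Pd/C, EtOAc–EtOH) cleaves both benzylic acetates and the benzyl ether, so the fallback comes back to the route at 14.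

**Step 5.**
- Risks:
  - The phenol may consume borane unevenly.
  - The alkylborane may undergo protodeboronation or beta-hydride elimination.
  - The aqueous base may erode the silyl ether.
- Fallback: the sp3–sp2 coupling is replaced by an sp–sp2 coupling followed by a poisoned hydrogenation.
  - It sets out from 7, which is homologated with the Ohira–Bestmann reagent (K2CO3, MeOH) to the alkyne F6.
  - Sonogashira coupling with 6 gives the diarylalkyne F7.
  - H2 over Pd/C in the presence of pyridine saturates the alkyne while the phenolic benzyl ether is kept, so the fallback comes back to the route at 10.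

## Further compounds

F1 | step 6 | 4-[2-(benzyloxy)-5-[2-(3-{[tri(propan-2-yl)silyl]oxy}phenyl)ethyl]phenoxy]benzaldehyde | O=Cc1ccc(Oc2cc(CCc3cccc(O[Si](C(C)C)(C(C)C)C(C)C)c3)ccc2OCc2ccccc2)cc1
F2 | step 6 | 2-[3-(2-{4-(benzyloxy)-3-(4-formylphenoxy)phenyl}ethyl)phenoxy]-3-methoxybenzaldehyde | COc1cccc(C=O)c1Oc1cccc(CCc2ccc(OCc3ccccc3)c(Oc3ccc(C=O)cc3)c2)c1
F3 | step 6 | macrocyclic stilbene, O-benzyl protected (E/Z mixture, A–CH=CH–D) | COc1cccc2c1Oc1cccc(c1)CCc1ccc(OCc3ccccc3)c(c1)Oc1ccc(cc1)C=C2
F4 | step 7 | macrocyclic 1,2-diol, O-benzyl protected (diastereomer mixture) | COc1cccc2c1Oc1cccc(c1)CCc1ccc(OCc3ccccc3)c(c1)Oc1ccc(cc1)C(O)C2O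
F5 | step 7 | macrocyclic 1,2-diacetate, O-benzyl protected (diastereomer mixture) | COc1cccc2c1Oc1cccc(c1)CCc1ccc(OCc3ccccc3)c(c1)Oc1ccc(cc1)C(OC(C)=O)C2OC(C)=O
F6 | step 5 | 2-(benzyloxy)-5-ethynylphenol | C#Cc1ccc(OCc2ccccc2)c(O)c1
F7 | step 5 | 2-(benzyloxy)-5-[(3-{[tri(propan-2-yl)silyl]oxy}phenyl)ethynyl]phenol | CC(C)[Si](Oc1cccc(C#Cc2ccc(OCc3ccccc3)c(O)c2)c1)(C(C)C)C(C)C
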